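**Plan**
Numbering: ring A is the oxygenated ring, with C1 (CMe2), C2, C3 (O-bearing), C4, C5 (C-methyl) and C6 (chain-bearing). C7=C8 is the first chain alkene, and ring B is the unoxygenated trimethylcyclohexene.
Cuts, in retrosynthetic order: (a) the oleate C(=O)–O3 bond. (b) C7=C8, a Wittig union of a C10 ring-A phosphonium salt with commercial C30 beta-apo-8'-carotenal, which brings ring B and eight E chain alkenes. (c) C7–P, with allylic transposition back to C5(OH)–C6(=C7H2). (d) C5–C6 of ring A. (e) C3–C4, by aldol.
Enabling feature: ring A holds a tetrasubstituted C5=C6 alkene that carries exocyclic C7 and abuts quaternary C1. The triad C5=C6–C7 is the transposed form of a 1-methyl-2-methylenecyclohexanol. That alcohol is the direct product of a C5 ketyl radical closing 6-exo-dig on a C6≡C7 alkyne hung on C1, so one acyclic C10 alkynyl ketone holds every carbon of ring A plus C7.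
Forward order: alkyne C6≡C7 on C1, C3 aldehyde by ozonolysis, aldol with acetone, silylation, closure of ring A (the only ring closure, since ring B is bought), phosphonium salt, C10 + C30 Wittig, oleoylation.
Stereochemistry: C3 (R in the target) comes from the L-proline aldol and is never touched again. The transient C5 centre is erased. C7=C8 becomes E through the Wittig step plus thermal equilibration. The other E alkenes come from 10 and the Z alkene from oleic acid.

Key step: step 5

Assumption: compound 8 is drawn as the C5 epimer expected to dominate; the other epimer gives the same allyl cation in step 6 and needs no separation.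

Step 1
Reactants: 1 2,2-dimethylpent-4-enal
Product: 2 4,4-dimethylhex-1-en-5-yne
Conditions: dimethyl (1-diazo-2-oxopropyl)phosphonate (1.2 equiv), K2CO3 (2 equiv), MeOH, 0 °C to rt
Reagents that add atoms: dimethyl (1-diazo-2-oxopropyl)phosphonate, CC(=O)C(=[N+]=[N-])P(=O)(OC)OC
Why: The Seyferth-Gilbert homologation in its Ohira-Bestmann variant should turn the non-enolisable, alpha-quaternary aldehyde into the terminal alkyne (C6≡C7 on C1) under mild carbonate conditions that leave the allyl group alone.

Step 2
Reactants: 2 4,4-dimethylhex-1-en-5-yne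
Product: 4 3,3-dimethylpent-4-ynal, via secondary ozonide 3 (not isolated)
Conditions: O3, CH2Cl2, -78 °C, stopped at the first blue tint; then Me2S, -78 °C to rt
Reagents that add atoms: ozone, [O-][O+]=O
Why: Ozonolysis with reductive work-up cleaves the monosubstituted alkene far faster than the terminal alkyne, so stopping at the first excess of ozone should give the C3 aldehyde with the alkyne intact.

Step 3
Reactants: 4 3,3-dimethylpent-4-ynal; 5 acetone
Product: 6 (4S)-4-hydroxy-6,6-dimethyloct-7-yn-2-one
Conditions: L-proline (20 mol %), acetone-CHCl3 (1:4), rt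
Reagents that add atoms: none
Why: In this proline-catalysed direct asymmetric aldol reaction the acetone enamine attacks the Re face of the aldehyde within the hydrogen-bonded chair-like transition state, which sets C3 in the sense that becomes 3R in ring A, while the quaternary carbon beta to the aldehyde should slow self-aldolisation.

Step 4
Reactants: 6 (4S)-4-hydroxy-6,6-dimethyloct-7-yn-2-one
Product: 7 (4S)-6,6-dimethyl-4-(triethylsilyloxy)oct-7-yn-2-one
Conditions: Et3SiCl (1.1 equiv), imidazole (1.5 equiv), CH2Cl2, 0 °C
Reagents that add atoms: chlorotriethylsilane, CC[Si](Cl)(CC)CC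
Why: Standard imidazole-promoted O-silylation caps O3 under conditions too mild for beta-elimination, touches no stereocentre, and installs a group that survives step 5 and falls off by itself in step 6.

Step 5
Reactants: 7 (4S)-6,6-dimethyl-4-(triethylsilyloxy)oct-7-yn-2-one
Product: 8 (1S,5S)-1,3,3-trimethyl-2-methylidene-5-(triethylsilyloxy)cyclohexan-1-ol
Conditions: SmI2 (2.5 equiv), HMPA (10 equiv), t-BuOH (2 equiv), THF, slow addition of 7, 0 °C to rt
Reagents that add atoms: none
Why: SmI2 activated by HMPA (divalent samarium as one-electron donor) converts the C5 ketone into its ketyl radical anion, so that the normally electrophilic carbonyl carbon attacks C6 of the unactivated alkyne as a nucleophilic radical; the C7 vinyl radical so formed is quenched by hydrogen abstraction from THF or by a second electron transfer and protonation by t-BuOH, which leaves the exocyclic C6=C7H2 methylene and the trivalent samarium alkoxide of 8. The closest known reaction type is the SmI2-mediated ketyl-alkyne reductive cyclisation of alkynyl ketones to 2-methylenecycloalkanols. Ring A closes in the 6-exo-dig mode through the C5-C6 bond, which is preferred over 7-endo-dig attack at C7 on stereoelectronic grounds and is accelerated by the gem-dimethyl group at C1. The only new stereocentre, C5, should be set by a chair-like transition state with the C3 silyloxy group and the bulky HMPA-solvated O-Sm group both equatorial (1,3-cis), but it is erased in step 6, so either epimer serves, and C3 lies two bonds from the radical centre and is not touched. The step needs cyclisation to outrun ketyl protonation, further reduction and pinacol coupling: slow addition of 7 to excess reagent keeps the ketyl dilute, the silyl cap removes the internal proton donor at O3, only a weak bulky alcohol is present, and no leaving group stands alpha to the ketone, so reductive C-O cleavage has no pathway.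

Step 6
Reactants: 8 (1S,5S)-1,3,3-trimethyl-2-methylidene-5-(triethylsilyloxy)cyclohexan-1-ol
Product: 9 {[(4R)-4-hydroxy-2,6,6-trimethylcyclohex-1-en-1-yl]methyl}triphenylphosphonium bromide
Conditions: PPh3·HBr (1.2 equiv), MeOH, rt, 24-48 h
Reagents that add atoms: triphenylphosphine hydrobromide, [Br-].c1ccc(cc1)[PH+](c1ccccc1)c1ccccc1
Why: In this acid-mediated SN1-type allylic substitution with transposition (the reaction type that turns tertiary vinyl carbinols into polyenyl Wittig salts) HBr ionises the tertiary allylic C5-OH, PPh3 captures the allyl cation at the unhindered primary terminus C7 so that the alkene moves into the tetrasubstituted C5=C6 position and the C5 centre vanishes, and the methanolic acid strips the labile triethylsilyl ether while the non-allylic C3 carbinol keeps its configuration.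

Step 7
Reactants: 9 {[(4R)-4-hydroxy-2,6,6-trimethylcyclohex-1-en-1-yl]methyl}triphenylphosphonium bromide; 10 all-E beta-apo-8'-carotenal
Product: 12 (3R)-beta-cryptoxanthin, via sodium alkoxide ylide 11 (not isolated)
Conditions: NaN(SiMe3)2 (2.1 equiv), THF, -78 to 0 °C; then 10 in THF, 0 °C to rt; aqueous work-up; heptane, reflux (Z to E equilibration); dark, Ar
Reagents that add atoms: none
Why: The Wittig olefination of the semistabilised cyclogeranyl-type ylide with the non-enolisable polyene aldehyde forms C7=C8, where a 7Z alkene would clash with the C1 and C5 methyl groups, so the E isomer should prevail and thermal equilibration should converge any Z material on the all-E polyene, with the C3 alkoxide a spectator.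

Step 8
Reactants: 12 (3R)-beta-cryptoxanthin; 13 oleic acid
Product: 14 (3R)-beta-cryptoxanthin oleate (target)
Conditions: DCC (1.3 equiv), DMAP (0.2 equiv), CH2Cl2, rt, dark, Ar
Reagents that add atoms: none
Why: Steglich esterification acylates O3 without breaking the C3-O bond, so the R configuration is retained, and the neutral, light- and oxygen-free conditions should leave the polyene and the Z alkene of the acyl chain unchanged.

**Compound list**
1 | 2,2-dimethylpent-4-enal | C=CCC(C)(C)C=O | starting material
2 | 4,4-dimethylhex-1-en-5-yne | C=CCC(C)(C)C#C | intermediate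
3 | 3-(2,2-dimethylbut-3-yn-1-yl)-1,2,4-trioxolane (secondary ozonide, racemic at the acetal carbon, which is lost) | C#CC(C)(C)CC1OCOO1 | intermediate
4 | 3,3-dimethylpent-4-ynal | C#CC(C)(C)CC=O | intermediate
5 | acetone | CC(C)=O | starting material
6 | (4S)-4-hydroxy-6,6-dimethyloct-7-yn-2-one | O[C@@H](CC(C)(C)C#C)CC(C)=O | intermediate
7 | (4S)-6,6-dimethyl-4-(triethylsilyloxy)oct-7-yn-2-one | CC[Si](CC)(CC)O[C@@H](CC(C)(C)C#C)CC(C)=O | intermediate
8 | (1S,5S)-1,3,3-trimethyl-2-methylidene-5-(triethylsilyloxy)cyclohexan-1-ol | CC[Si](CC)(CC)O[C@@H]1C[C@](C)(O)C(=C)C(C)(C)C1 | intermediate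
9 | {[(4R)-4-hydroxy-2,6,6-trimethylcyclohex-1-en-1-yl]methyl}triphenylphosphonium bromide | [Br-].O[C@@H]1CC(C)=C(C[P+](c2ccccc2)(c2ccccc2)c2ccccc2)C(C)(C)C1 | intermediate
10 | all-E beta-apo-8'-carotenal | O=C/C(C)=C/C=C/C(C)=C/C=C/C=C(C)/C=C/C=C(C)/C=C/C1=C(C)CCCC1(C)C | starting material
11 | sodium (1R)-3,5,5-trimethyl-4-[(triphenylphosphoranylidene)methyl]cyclohex-3-en-1-olate | [Na+].[O-][C@@H]1CC(C)=C(C=P(c2ccccc2)(c2ccccc2)c2ccccc2)C(C)(C)C1 | intermediate
12 | (3R)-beta-cryptoxanthin, (3R)-beta,beta-caroten-3-ol | O[C@@H]1CC(C)=C(/C=C/C(C)=C/C=C/C(C)=C/C=C/C=C(C)/C=C/C=C(C)/C=C/C2=C(C)CCCC2(C)C)C(C)(C)C1 | intermediate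
13 | oleic acid, (9Z)-octadec-9-enoic acid | CCCCCCCC/C=C\CCCCCCCC(=O)O | starting material
14 | (3R)-beta-cryptoxanthin oleate | CCCCCCCC/C=C\CCCCCCCC(=O)O[C@@H]1CC(C)=C(/C=C/C(C)=C/C=C/C(C)=C/C=C/C=C(C)/C=C/C=C(C)/C=C/C2=C(C)CCCC2(C)C)C(C)(C)C1 | target

Total step count: 8. Longest linear sequence: 8 (1 to 14).

**Steps most likely to fail**

Step 5. Three failures are possible:
- The ketyl may be protonated and reduced before it cyclises.
- It may dimerise by pinacol coupling.
- It may attack the less crowded alkyne terminus in the 7-endo mode, because C6 stands next to quaternary C1.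

The fallback closes the same C5=C6 bond by polar chemistry. It sets out from 7 and returns at 9.
- Anti-Markovnikov hydration of the alkyne of 7 with RuCl(C5H5)(Ph2PCH2PPh2) in aqueous 2-propanol would give (5S)-3,3-dimethyl-7-oxo-5-(triethylsilyloxy)octanal F1.
- Piperidinium acetate in warm toluene would convert the aldehyde into its enamine. Its C6 attacks the C5 ketone, and dehydration (intramolecular aldol condensation) would give (4R)-2,6,6-trimethyl-4-(triethylsilyloxy)cyclohex-1-ene-1-carbaldehyde F2.
- NaBH4 with CeCl3 in MeOH would reduce this to [(4R)-2,6,6-trimethyl-4-(triethylsilyloxy)cyclohex-1-en-1-yl]methanol F3.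
- PPh3·HBr in MeOH would ionise F3 to the same allyl cation as in step 6 and deliver 9.

Step 3. Facial selectivity may be insufficient with an alpha-unbranched aldehyde, turnover may be slow, and the aldol may dehydrate to the enone. The crystalline salt 9 offers a later point for enantiomeric enrichment.

The fallback replaces catalyst control by reagent control. It sets out from 4 and returns at 7.
- Brown methallylation of 4 uses the borane made from (+)-B-methoxydiisopinocampheylborane and CH2=C(CH3)CH2MgCl (Et2O, -78 °C, then NaOH/H2O2). It would give (4R)-2,6,6-trimethyloct-1-en-7-yn-4-ol F4.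
- Et3SiCl and imidazole would give triethyl{[(4R)-2,6,6-trimethyloct-1-en-7-yn-4-yl]oxy}silane F5.
- Ozonolysis of the 1,1-disubstituted alkene (O3, then Me2S), which reacts ahead of the alkyne, would unveil the methyl ketone of 7.

Step 7. The crowded ylide, flanked by the C1 and C5 methyl groups, may add sluggishly and decay before it reacts. Geometrical scrambling of the polyene may also complicate isolation.

The fallback reverses the polarity of the C7=C8 union. It sets out from 8 and 10 and returns at 12.
- Babler-Dauben oxidative transposition of 8 with pyridinium chlorochromate, [C5H5NH][CrO3Cl], and NaOAc in CH2Cl2 would give (4R)-2,6,6-trimethyl-4-(triethylsilyloxy)cyclohex-1-ene-1-carbaldehyde F2, the compound already met above.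
- NaBH4 would reduce 10 to all-E beta-apo-8'-carotenol F6.
- PPh3·HBr in MeOH would convert this into (beta-apo-8'-carotenyl)triphenylphosphonium bromide F7.
- Wittig reaction of F7 (NaOMe, CH2Cl2-MeOH) with F2 would give (3R)-3-(triethylsilyloxy)-beta,beta-carotene F8.
- Bu4NF in THF would release 12.

**Further compounds**
F1 | step 5 | (5S)-3,3-dimethyl-7-oxo-5-(triethylsilyloxy)octanal | CC[Si](CC)(CC)O[C@@H](CC(C)(C)CC=O)CC(C)=O
F2 | step 5 | (4R)-2,6,6-trimethyl-4-(triethylsilyloxy)cyclohex-1-ene-1-carbaldehyde | CC[Si](CC)(CC)O[C@@H]1CC(C)=C(C=O)C(C)(C)C1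
F3 | step 5 | [(4R)-2,6,6-trimethyl-4-(triethylsilyloxy)cyclohex-1-en-1-yl]methanol | CC[Si](CC)(CC)O[C@@H]1CC(C)=C(CO)C(C)(C)C1
F4 | step 3 | (4R)-2,6,6-trimethyloct-1-en-7-yn-4-ol | O[C@@H](CC(C)(C)C#C)CC(C)=C
F5 | step 3 | triethyl{[(4R)-2,6,6-trimethyloct-1-en-7-yn-4-yl]oxy}silane | CC[Si](CC)(CC)O[C@@H](CC(C)(C)C#C)CC(C)=C
F6 | step 7 | all-E beta-apo-8'-carotenol | OC/C(C)=C/C=C/C(C)=C/C=C/C=C(C)/C=C/C=C(C)/C=C/C1=C(C)CCCC1(C)C
F7 | step 7 | (beta-apo-8'-carotenyl)triphenylphosphonium bromide | [Br-].C(/C(C)=C/C=C/C(C)=C/C=C/C=C(C)/C=C/C=C(C)/C=C/C1=C(C)CCCC1(C)C)[P+](c1ccccc1)(c1ccccc1)c1ccccc1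
F8 | step 7 | (3R)-3-(triethylsilyloxy)-beta,beta-carotene | CC[Si](CC)(CC)O[C@@H]1CC(C)=C(/C=C/C(C)=C/C=C/C(C)=C/C=C/C=C(C)/C=C/C=C(C)/C=C/C2=C(C)CCCC2(C)C)C(C)(C)C1
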